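**Plan**
- The last disconnection is the O–Si bond of a triisopropylsilyl ether on the benzylic alcohol of ring B; the target has no stereocentre and no stereogenic double bond.
- Ring A (the benzoate ring) is then cut at two C–C bonds, C4–C5 and C6–C1. The run C1 (CO2Me), C2 (O-prenyl), C3 (H), C4 (CH3) is C3 to C6 of a 3-carbomethoxy-4-prenyloxy-6-methylpyran-2-one, and C5 plus the aryloxy-bearing C6 are the two carbons of an aryl ethynyl ether, so the diaryl ether oxygen comes in already attached to ring B.
- Forward, arm 1 (2 steps): dimethyl malonate and diketene give the 4-hydroxypyranone ester, which is O-prenylated.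
- Forward, arm 2 (5 steps): 2,4-dimethoxyphenol is ortho-formylated, reduced, silylated at the benzylic oxygen, converted into the dichlorovinyl ether and eliminated to the ethynyl ether.
- The arms meet in an inverse-demand [4+2] cycloaddition followed by loss of CO2, which closes ring A with all substituents in place; fluoride then frees the alcohol.
- Stereochemistry: nothing to set; the (E) geometry of the dichlorovinyl ether and the bridgehead centres of the bicyclic adduct are transient.

Key step: step 8

Assumption: the terminal aryl ethynyl ether 15 has no C–H positioned for ketene-forming retro-ene fragmentation, so it is taken to survive 110 °C in dry, neutral toluene.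

**Route**

Step 1
Reactants: 1 dimethyl malonate; 2 diketene
Product: 4 methyl 4-hydroxy-6-methyl-2-oxo-2H-pyran-3-carboxylate, via acylmalonate 3 (not isolated)
Conditions: NaH, THF, 0 °C; then 2, −10 °C → rt; aq. HCl
Reagents that add atoms: none
Why: C-acylation of sodiomalonate by diketene (acyl–oxygen opening of the β-lactone) gives 3, whose ketone enolate oxygen should lactonise onto one ester with loss of methanol, a known malonate–diketene pyranone synthesis driven by formation of the stabilised vinylogous-acid anion.

Step 2
Reactants: 4 methyl 4-hydroxy-6-methyl-2-oxo-2H-pyran-3-carboxylate; 5 prenyl bromide (1-bromo-3-methylbut-2-ene)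
Product: 6 methyl 6-methyl-4-[(3-methylbut-2-en-1-yl)oxy]-2-oxo-2H-pyran-3-carboxylate
Conditions: K2CO3, DMF, rt
Reagents that add atoms: none
Why: Williamson-type O-alkylation of a vinylogous carboxylic acid, in which the potassium salt of 4 should be alkylated by the primary allylic bromide at the 4-oxygen in a dipolar aprotic solvent because C3 is blocked by the ester and the conjugated 4-alkoxypyran-2-one is the more stable O-alkyl isomer.

Step 3
Reactants: 7 2,4-dimethoxyphenol
Product: 9 2-hydroxy-3,5-dimethoxybenzaldehyde, via magnesium salicyl alkoxide 8 (not isolated)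
Conditions: MgCl2, Et3N, (CH2O)n, MeCN, reflux; aq. HCl
Reagents that add atoms: paraformaldehyde (as formaldehyde), C=O
Why: Casnati–Skattebøl ortho-formylation, in which the chloromagnesium phenoxide delivers formaldehyde only to the single free ortho carbon and the magnesium-bound benzylic alkoxide 8 is oxidised in the flask by hydride transfer to a second formaldehyde, so the aldehyde is the isolable product.

Step 4
Reactants: 9 2-hydroxy-3,5-dimethoxybenzaldehyde
Product: 10 2-(hydroxymethyl)-4,6-dimethoxyphenol
Conditions: NaBH4, MeOH, 0 °C
Reagents that add atoms: none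
Why: Borohydride reduction of an aryl aldehyde to the benzylic alcohol is fast at 0 °C and leaves the phenol and the methyl ethers untouched.

Step 5
Reactants: 10 2-(hydroxymethyl)-4,6-dimethoxyphenol
Product: 11 2,4-dimethoxy-6-[(triisopropylsilyloxy)methyl]phenol
Conditions: iPr3SiCl (1.05 equiv), imidazole, CH2Cl2, 0 °C → rt
Reagents that add atoms: chlorotriisopropylsilane, CC(C)[Si](Cl)(C(C)C)C(C)C
Why: Selective silylation, in which the bulky chlorosilane should react at the unhindered primary benzylic hydroxyl much faster than at a phenol flanked by two ortho substituents, as is usual for salicyl alcohols.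

Step 6
Reactants: 11 2,4-dimethoxy-6-[(triisopropylsilyloxy)methyl]phenol
Product: 12 2-[(E)-1,2-dichloroethenyloxy]-1,5-dimethoxy-3-[(triisopropylsilyloxy)methyl]benzene
Conditions: Cl2C=CHCl, K2CO3, DMF, 70 °C
Reagents that add atoms: trichloroethylene, ClC=C(Cl)Cl
Why: Base converts trichloroethylene into dichloroacetylene in the flask and the phenoxide adds to it in anti fashion to give the (E)-1,2-dichlorovinyl ether, the standard entry to aryl ynol ethers, under conditions that a silyl ether tolerates.

Step 7
Reactants: 12 2-[(E)-1,2-dichloroethenyloxy]-1,5-dimethoxy-3-[(triisopropylsilyloxy)methyl]benzene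
Product: 15 2-(ethynyloxy)-1,5-dimethoxy-3-[(triisopropylsilyloxy)methyl]benzene, via chloroethynyl ether 13 (not isolated), via lithium acetylide 14 (not isolated)
Conditions: n-BuLi (2.3 equiv), THF, −78 → −40 °C; H2O, −78 °C
Reagents that add atoms: none
Why: The established dichlorovinyl ether-to-ynol ether elimination, in which vinylic deprotonation and loss of LiCl give 13, chlorine–lithium exchange with the second equivalent gives 14 and cold protonation releases the terminal alkyne, while the fully substituted ortho positions and the robust silyl ether leave no competing site for the base.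

Step 8
Reactants: 6 methyl 6-methyl-4-[(3-methylbut-2-en-1-yl)oxy]-2-oxo-2H-pyran-3-carboxylate; 15 2-(ethynyloxy)-1,5-dimethoxy-3-[(triisopropylsilyloxy)methyl]benzene (1.5 equiv)
Product: 17 methyl 2-{2,4-dimethoxy-6-[(triisopropylsilyloxy)methyl]phenoxy}-4-methyl-6-[(3-methylbut-2-en-1-yl)oxy]benzoate, via bicyclic lactone 16 (not isolated)
Conditions: PhMe, 110 °C, sealed tube, Ar
Reagents that add atoms: none
Why: Proposed new method: the alkyne of 15, made electron-rich by the aryloxy oxygen, should add across C3 and C6 of the electron-poor diene of 6 (lowered in energy by the lactone and the C3 ester) in an asynchronous inverse-electron-demand Diels–Alder reaction, and the 2-oxabicyclo[2.2.2]octadienone 16 so formed should expel CO2 by retro-[4+2] at the same temperature. The closest known reaction type is the cycloaddition of 3-carbomethoxypyran-2-ones with ketene acetals, ynamines and alkoxyalkynes followed by CO2 extrusion to give benzoates; an aryl ethynyl ether on a 4-alkoxy-6-methylpyranone has not been shown. Ring A closes by an intermolecular [4+2] that forms both new ring bonds (pyranone C6 to the terminal alkyne carbon, which is C4–C5 of the target, and pyranone C3 to the oxygen-bearing alkyne carbon, which is C6–C1), and aromatisation follows from the CO2 loss alone, without oxidation or elimination. No stereocentre is created, since the two bridgehead centres of racemic 16 disappear on aromatisation. The step needs the aryloxy carbon to end next to the ester carbon, and the matched polarisation should secure this: the nucleophilic terminal alkyne carbon attacks C6, the position δ to both carbonyl groups (C4 being deactivated by its alkoxy donor), and the developing aryloxy-stabilised cation is captured by the malonate-like C3. It also needs the prenyl group to stay put, which is expected because a [3,3] shift to the ester-bearing C3 would have to build two adjacent quaternary carbons and the unactivated trisubstituted alkene is no match for the diene.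

Step 9
Reactants: 17 methyl 2-{2,4-dimethoxy-6-[(triisopropylsilyloxy)methyl]phenoxy}-4-methyl-6-[(3-methylbut-2-en-1-yl)oxy]benzoate
Product: 18 methyl 2-[2-(hydroxymethyl)-4,6-dimethoxyphenoxy]-4-methyl-6-[(3-methylbut-2-en-1-yl)oxy]benzoate
Conditions: Bu4NF, AcOH, THF, 0 °C → rt
Reagents that add atoms: none
Why: Fluoride-mediated desilylation of a primary silyl ether, driven by the strong Si–F bond, with acetic acid buffering so that the freed alkoxide does not attack the methyl ester across the diaryl ether to form an eight-membered lactone.

**Compound list**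

1 | dimethyl malonate | COC(=O)CC(=O)OC | starting material
2 | diketene (4-methylideneoxetan-2-one) | C=C1CC(=O)O1 | starting material
3 | dimethyl 2-(3-oxobutanoyl)malonate (present as its sodium enolate) | COC(=O)C(C(=O)OC)C(=O)CC(C)=O | intermediate (not isolated)
4 | methyl 4-hydroxy-6-methyl-2-oxo-2H-pyran-3-carboxylate | COC(=O)C1=C(O)C=C(C)OC1=O | intermediate
5 | prenyl bromide (1-bromo-3-methylbut-2-ene) | CC(C)=CCBr | starting material
6 | methyl 6-methyl-4-[(3-methylbut-2-en-1-yl)oxy]-2-oxo-2H-pyran-3-carboxylate | COC(=O)C1=C(OCC=C(C)C)C=C(C)OC1=O | intermediate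
7 | 2,4-dimethoxyphenol | COc1ccc(O)c(OC)c1 | starting material
8 | chloromagnesium 2-(hydroxymethyl)-4,6-dimethoxyphenoxide | COc1cc(CO)c(O[Mg]Cl)c(OC)c1 | intermediate (not isolated)
9 | 2-hydroxy-3,5-dimethoxybenzaldehyde | COc1cc(C=O)c(O)c(OC)c1 | intermediate
10 | 2-(hydroxymethyl)-4,6-dimethoxyphenol | COc1cc(CO)c(O)c(OC)c1 | intermediate
11 | 2,4-dimethoxy-6-[(triisopropylsilyloxy)methyl]phenol | COc1cc(CO[Si](C(C)C)(C(C)C)C(C)C)c(O)c(OC)c1 | intermediate
12 | 2-[(E)-1,2-dichloroethenyloxy]-1,5-dimethoxy-3-[(triisopropylsilyloxy)methyl]benzene | Cl/C=C(/Cl)Oc1c(CO[Si](C(C)C)(C(C)C)C(C)C)cc(OC)cc1OC | intermediate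
13 | 2-(chloroethynyloxy)-1,5-dimethoxy-3-[(triisopropylsilyloxy)methyl]benzene | ClC#COc1c(CO[Si](C(C)C)(C(C)C)C(C)C)cc(OC)cc1OC | intermediate (not isolated)
14 | lithium {2,4-dimethoxy-6-[(triisopropylsilyloxy)methyl]phenoxy}acetylide | [Li]C#COc1c(CO[Si](C(C)C)(C(C)C)C(C)C)cc(OC)cc1OC | intermediate (not isolated)
15 | 2-(ethynyloxy)-1,5-dimethoxy-3-[(triisopropylsilyloxy)methyl]benzene | C#COc1c(CO[Si](C(C)C)(C(C)C)C(C)C)cc(OC)cc1OC | intermediate
16 | racemic methyl 8-aryloxy-1-methyl-3-oxo-5-(prenyloxy)-2-oxabicyclo[2.2.2]octa-5,7-diene-4-carboxylate (aryl = 2,4-dimethoxy-6-[(triisopropylsilyloxy)methyl]phenyl) | COC(=O)C12C(=O)OC(C)(C=C1OCC=C(C)C)C=C2Oc1c(CO[Si](C(C)C)(C(C)C)C(C)C)cc(OC)cc1OC | intermediate (not isolated)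
17 | methyl 2-{2,4-dimethoxy-6-[(triisopropylsilyloxy)methyl]phenoxy}-4-methyl-6-[(3-methylbut-2-en-1-yl)oxy]benzoate | COC(=O)c1c(OCC=C(C)C)cc(C)cc1Oc1c(CO[Si](C(C)C)(C(C)C)C(C)C)cc(OC)cc1OC | intermediate
18 | methyl 2-[2-(hydroxymethyl)-4,6-dimethoxyphenoxy]-4-methyl-6-[(3-methylbut-2-en-1-yl)oxy]benzoate | COC(=O)c1c(OCC=C(C)C)cc(C)cc1Oc1c(CO)cc(OC)cc1OC | target

**Count and risks**

Total step count: 9. Longest linear sequence: 7 steps (steps 3 to 9, from 2,4-dimethoxyphenol).

Steps most likely to fail:

1. Step 8 (proposed new method). The cycloaddition may be too slow at temperatures the ynol ether survives, because the 4-prenyloxy donor raises the acceptor orbital of the diene; oligomerisation of 15 or a thermal shift of the prenyl group could then outrun ring formation. The fallback makes the diaryl ether bond by known palladium-catalysed C–O coupling. It sets out from phenol 11 and prenyl bromide 5. Purchased methyl 2,6-dihydroxy-4-methylbenzoate F1 is mono-O-alkylated with 5 (K2CO3, acetone, reflux; the second hydroxyl stays hydrogen-bonded to the ester) to methyl 2-hydroxy-4-methyl-6-[(3-methylbut-2-en-1-yl)oxy]benzoate F2. Tf2O and pyridine in CH2Cl2 at 0 °C convert F2 into methyl 4-methyl-2-[(3-methylbut-2-en-1-yl)oxy]-6-(trifluoromethylsulfonyloxy)benzoate F3. Buchwald–Hartwig etherification of F3 with 11 (Pd(OAc)2 as source of zerovalent palladium, 2-di-tert-butylphosphino-2',4',6'-triisopropylbiphenyl, K3PO4, PhMe, 100 °C) should give 17, where the route is rejoined before step 9.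

2. Step 2. The enolate of 4 is ambident, so alkylation may go partly to the lactone carbonyl oxygen or to C3, and the chelated enol may react sluggishly. The fallback sets out from 4 and uses a Mitsunobu reaction with 3-methylbut-2-en-1-ol (PPh3, diisopropyl azodicarboxylate, THF, 0 °C → rt), which activates the alcohol instead of the enolate and is the usual way to 4-alkoxypyran-2-ones from acidic 4-hydroxypyranones. It returns to the route at 6 and makes no new compound.

3. Step 7. The terminal ynol ether may be hydrated or oligomerised during aqueous quench and chromatography. The fallback sets out from 12: acetylide 14 is generated as before but trapped with Me3SiCl to give 1,5-dimethoxy-3-[(triisopropylsilyloxy)methyl]-2-[(trimethylsilyl)ethynyloxy]benzene F4, which should tolerate purification and storage. K2CO3 in MeOH at 0 °C removes the alkynyl silyl group just before the cycloaddition, returning the route at 15, which is used without chromatography.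

**Further compounds**

F1 | step 8 | methyl 2,6-dihydroxy-4-methylbenzoate (purchased starting material of the fallback) | COC(=O)c1c(O)cc(C)cc1O
F2 | step 8 | methyl 2-hydroxy-4-methyl-6-[(3-methylbut-2-en-1-yl)oxy]benzoate | COC(=O)c1c(O)cc(C)cc1OCC=C(C)C
F3 | step 8 | methyl 4-methyl-2-[(3-methylbut-2-en-1-yl)oxy]-6-(trifluoromethylsulfonyloxy)benzoate | COC(=O)c1c(OS(=O)(=O)C(F)(F)F)cc(C)cc1OCC=C(C)C
F0 | step 2 | none | none
F4 | step 7 | 1,5-dimethoxy-3-[(triisopropylsilyloxy)methyl]-2-[(trimethylsilyl)ethynyloxy]benzene | C[Si](C)(C)C#COc1c(CO[Si](C(C)C)(C(C)C)C(C)C)cc(OC)cc1OC
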